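## Retrosynthetic overview
1. The strategy rests on the C2–C1–C5–C6 chain of the 3,7-dioxabicyclo[3.3.0]octane. Each bridgehead (C1, C5) carries one oxymethylene (C8, C4) and one aryl-bearing carbon (C2, C6). Cutting O3–C2 and O7–C6 and joining C2 to C6 on paper folds both tetrahydrofuran rings into a trans-1,2-bis(hydroxymethyl)-3,4-diarylcyclobutane.
2. That cyclobutane is a reduced head-to-head cinnamate photodimer. The two different cinnamic acids are loaded one after the other onto C2-symmetric threitol acetonide, which makes the [2+2] intramolecular, head-to-head and facially biased.
3. Ring order: dioxolane tether (bought), then cyclobutane with a temporary ten-membered dilactone (photocycloaddition), then hydride removal of the tether. Both tetrahydrofuran rings then form together as the aryl-C/aryl-C cyclobutane bond is broken oxidatively.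
4. C1 and C5 are fixed in the photocycloaddition and never touched again. The aryl-bearing cyclobutane centres are sacrificial, and C2 and C6 are written anew by the bridgeheads in the ring-opening step.

Key step: step 6

The tether enantiomer that induces the (S,S) configuration at the two carboxyl-bearing cyclobutane carbons is not assigned in advance. Both enantiomers of the diol are commercial.

## Route

Step 1
Reactants: 1 sinapic acid
Product: 2 O-acetylsinapic acid, (E)-3-(4-acetoxy-3,5-dimethoxyphenyl)prop-2-enoic acid
Conditions: Ac2O, pyridine, rt; then H2O
Reagents that add atoms: acetic anhydride, CC(=O)OC(C)=O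
Why: Standard pyridine-promoted O-acetylation of a phenol; any mixed carboxylic-acetic anhydride is hydrolysed in the aqueous quench, and no stereocentre is involved.

Step 2
Reactants: 3 (E)-3,4,5-trimethoxycinnamic acid; 4 trans-2,2-dimethyl-1,3-dioxolane-4,5-dimethanol (2,3-O-isopropylidenethreitol), using the enantiomer that gives the (S,S) carboxyl-bearing centres of 7
Product: 5 [trans-5-(hydroxymethyl)-2,2-dimethyl-1,3-dioxolan-4-yl]methyl (E)-3-(3,4,5-trimethoxyphenyl)prop-2-enoate
Conditions: 4 (3 equiv), N,N'-diisopropylcarbodiimide, 4-(dimethylamino)pyridine (10 mol %), CH2Cl2, 0 °C → rt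
Reagents that add atoms: none
Why: Steglich esterification in which the excess of the C2-symmetric diol (two equivalent hydroxyls) keeps diacylation low, the water-soluble surplus diol is washed out and recovered, and the dioxolane stereocentres are untouched.

Step 3
Reactants: 2 O-acetylsinapic acid; 5 tether mono(3,4,5-trimethoxycinnamate)
Product: 6 mixed diester of the trans-dioxolane-4,5-dimethanol, with one CH2O carrying (E)-3,4,5-trimethoxycinnamoyl and the other (E)-4-acetoxy-3,5-dimethoxycinnamoyl
Conditions: N,N'-diisopropylcarbodiimide, 4-(dimethylamino)pyridine (10 mol %), CH2Cl2, 0 °C → rt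
Reagents that add atoms: none
Why: Second Steglich esterification at the only remaining hydroxyl; the aryl acetate, flanked by two methoxy groups, should tolerate the catalytic acyl-transfer base at low temperature, and both alkenes stay E.

Step 4
Reactants: 6 mixed bis(cinnamate)
Product: 7 all-trans head-to-head cyclobutane fused to a ten-membered dilactone. The two lactone-carbonyl-bearing carbons are (S,S), and the carbons bearing 4-acetoxy-3,5-dimethoxyphenyl and 3,4,5-trimethoxyphenyl are (R,R). Every substituent is trans to both neighbours, and the trans-dioxolane is retained.
Conditions: thioxanthen-9-one (10 mol %), degassed CH2Cl2 (3 mM), 405 nm LED, −20 °C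
Reagents that add atoms: none
Why: Triplet-sensitised intramolecular [2+2] photocycloaddition of a diol-tethered bis(cinnamate), a known reaction type, in which the tether enforces head-to-head union through a 1,4-diradical (most likely the bis-benzylic one from Cα–Cα bonding) that closes to the least crowded all-trans ring, while the twist of the trans-dioxolane within the forming ten-membered dilactone selects which pair of alkene faces meet and so sets the carboxyl-bearing centres (S,S) (tether enantiomer chosen accordingly), with the aryl-bearing centres following as (R,R).

Step 5
Reactants: 7 tethered cyclobutane dilactone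
Product: 8 [(1S,2S,3R,4R)-3-(4-hydroxy-3,5-dimethoxyphenyl)-4-(3,4,5-trimethoxyphenyl)cyclobutane-1,2-diyl]dimethanol
Conditions: LiAlH4 (excess), THF, 0 °C → rt; then aq. potassium sodium tartrate, aq. NH4Cl
Reagents that add atoms: none
Why: Exhaustive LiAlH4 ester reduction takes both lactone carbonyls to primary alcohols, which releases the tether, and cleaves the aryl acetate to the phenol in the same pot; the all-trans array is already the most stable one, so no centre should drift.

Step 6
Reactants: 8 cyclobutane diol-phenol
Product: 11 (1S,2R,5S,6R)-2-(4-hydroxy-3,5-dimethoxyphenyl)-6-(3,4,5-trimethoxyphenyl)-3,7-dioxabicyclo[3.3.0]octane (target CID53356312), via ring-opened quinone methide benzylic cation 9 (not isolated), via monocyclic tetrahydrofuran quinone methide 10 (not isolated)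
Conditions: 2,3-dichloro-5,6-dicyanobenzoquinone (DDQ, 1.0 equiv, slow addition), 2,6-di-tert-butylpyridine, 4 Å MS, CH2Cl2/(CF3)2CHOH 9:1, −40 → 0 °C
Reagents that add atoms: none
Why: Proposed new method: DDQ removes an electron and a proton from the syringyl phenol of 8, and the phenoxyl radical, with spin at the para carbon, breaks the adjacent strained and doubly benzylic C3–C4 ring bond by β-scission to a para-quinone methide and a 3,4,5-trimethoxybenzyl radical, which the reduced quinone partner oxidises at once to cation 9. The cationic carbon (future C6) is taken by the hydroxymethyl oxygen of the carbon two atoms away in a 5-exo-trig closure to 10, and the quinone methide carbon (future C2) is then taken by the other hydroxymethyl oxygen in a 5-exo-trig oxa-Michael addition that restores the phenol and completes the cis-fused bicycle 11. The closest known reaction types are the single-electron oxidative ring opening of arylcyclopropanes and 1,2-diarylcyclobutanes with nucleophile capture and the double oxa-Michael closure of the bis(quinone methide) formed when 4-hydroxycinnamyl alcohols are dimerised oxidatively, an intermediate that 9 matches in connectivity and in relative configuration at its two central carbons while being unsymmetrical and a single enantiomer. C1 and C5 are the untouched (S,S) carbons of 8; C6 and C2 are each set by the neighbouring bridgehead through allylic 1,3-strain, which holds the bridgehead hydrogen in the plane of the cation or quinone methide so that the tethered oxygen arrives from the face of its own chain and the aryl group ends trans to C4 or C8, on the convex face, whatever the configuration of the two erased cyclobutane centres was. The step needs scission plus capture to outrun loss of the benzylic hydrogen, cleavage of the second ring bond (net cycloreversion to two cinnamyl alcohols) and Friedel-Crafts closure to an aryltetralin; ring strain, the overlap of the ring bond rather than the C–H bond with the aryl π system, the 1,3-placement of each hydroxymethyl to its benzylic carbon and the cold, base-buffered, weakly nucleophilic medium are what secure this. Slow addition of a single equivalent of oxidant keeps the product phenol from being oxidised further.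

## Compound list
1 | sinapic acid | COc1cc(/C=C/C(=O)O)cc(OC)c1O | starting material
2 | O-acetylsinapic acid | COc1cc(/C=C/C(=O)O)cc(OC)c1OC(C)=O | intermediate
3 | (E)-3,4,5-trimethoxycinnamic acid | COc1cc(/C=C/C(=O)O)cc(OC)c1OC | starting material
4 | trans-2,2-dimethyl-1,3-dioxolane-4,5-dimethanol (one enantiomer; the SMILES of 4–7 omit the stereocentres of the tether) | CC1(C)OC(CO)C(CO)O1 | starting material
5 | tether mono(3,4,5-trimethoxycinnamate), trans-dioxolane | CC1(C)OC(COC(=O)/C=C/c2cc(OC)c(OC)c(OC)c2)C(CO)O1 | intermediate
6 | mixed bis(cinnamate) of the tether, trans-dioxolane, both alkenes E | CC1(C)OC(COC(=O)/C=C/c2cc(OC)c(OC)c(OC)c2)C(COC(=O)/C=C/c2cc(OC)c(OC(C)=O)c(OC)c2)O1 | intermediate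
7 | all-trans head-to-head cyclobutane in a ten-membered dilactone with the trans-dioxolane | CC(=O)Oc1c(OC)cc(cc1OC)[C@@H]2[C@@H](c3cc(OC)c(OC)c(OC)c3)[C@H]4[C@H]2C(=O)OCC5OC(C)(C)OC5COC4=O | intermediate
8 | [(1S,2S,3R,4R)-3-(4-hydroxy-3,5-dimethoxyphenyl)-4-(3,4,5-trimethoxyphenyl)cyclobutane-1,2-diyl]dimethanol | COc1cc([C@@H]2[C@@H](c3cc(OC)c(OC)c(OC)c3)[C@H](CO)[C@H]2CO)cc(OC)c1O | intermediate
9 | ring-opened 2,6-dimethoxy-para-quinone methide with a 2,3-bis(hydroxymethyl) chain ending in the 3,4,5-trimethoxybenzyl cation (central carbons as in 8) | COC1=CC(=C[C@H](CO)[C@@H](CO)[CH+]c2cc(OC)c(OC)c(OC)c2)C=C(OC)C1=O | intermediate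
10 | tetrahydrofuran with 2-(3,4,5-trimethoxyphenyl) and 3-hydroxymethyl trans, and 3-hydroxymethyl and 4-(quinone methide methine) cis | COC1=CC(=C[C@@H]2CO[C@@H](c3cc(OC)c(OC)c(OC)c3)[C@@H]2CO)C=C(OC)C1=O | intermediate
11 | (1S,2R,5S,6R)-2-(4-hydroxy-3,5-dimethoxyphenyl)-6-(3,4,5-trimethoxyphenyl)-3,7-dioxabicyclo[3.3.0]octane | COc1cc([C@@H]2OC[C@@H]3[C@H]2CO[C@H]3c2cc(OC)c(OC)c(OC)c2)cc(OC)c1O | target

Total steps: 6. Longest linear sequence: 5 steps (3 + 4 → 5 → 6 → 7 → 8 → 11; the branch from 1 through 2 is equally long).

## Steps most likely to fail

**Step 6.**
- What may go wrong: after the first scission the second ring bond may also break, giving net cycloreversion and loss of all stereochemical information. The benzylic hydrogen may be lost instead of the ring bond. Traces of acid may epimerise C2 or C6 or divert the quinone methide into Friedel-Crafts closure. The product phenol may be oxidised further.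
- Fallback (known chemistry): it sets out from sinapic acid 1 and comes back at target 11.
- Fischer esterification (MeOH, cat. H2SO4, reflux) gives methyl sinapate F1.
- Excess iBu2AlH in toluene at 0 °C reduces it to sinapyl alcohol F2.
- FeCl3 in aqueous acetone couples two phenoxyl radicals at their β-carbons, and the bis(quinone methide) closes to racemic syringaresinol F3.
- One equivalent of MeI with K2CO3 in acetone caps one of the two equivalent phenols.
- The racemic monomethyl ether is freed from diphenol and dimethyl ether by chromatography.
- Preparative HPLC on a cellulose tris(3,5-dimethylphenylcarbamate) phase then delivers the (1S,2R,5S,6R) enantiomer 11.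

**Step 4.**
- What may go wrong: the diradical may close to the cis-diester (syn head-to-head) ring. The two alkene-face pairs may be poorly discriminated. E/Z cycling and intermolecular coupling may outpace the macrocyclic closure. Isomerism confined to the aryl-bearing carbons is harmless, because step 6 erases those centres.
- Fallback: it gives up the tether in favour of an untethered cross-dimerisation with resolution. It sets out from acids 2 and 3 and comes back at diol 8.
- Carboxylate alkylation of 2 (MeI, KHCO3, DMF) gives methyl (E)-4-acetoxy-3,5-dimethoxycinnamate F4.
- Fischer esterification of 3 gives methyl (E)-3,4,5-trimethoxycinnamate F5.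
- A concentrated MeCN solution of F4 with a fivefold excess of F5 is irradiated at 405 nm with thioxanthen-9-one. This is a known sensitised cinnamate dimerisation that favours the all-trans head-to-head isomer.
- It gives the racemic all-trans dimethyl cyclobutane-1,2-dicarboxylate heterodimer F6, which is separated by chromatography from the homodimer of the excess partner.
- LiAlH4 as in step 5 gives racemic 8, and preparative HPLC on an amylose tris(3,5-dimethylphenylcarbamate) phase gives (1S,2S,3R,4R)-8.

**Step 3.**
- What may go wrong: the acyl-transfer catalyst may move the acetyl group from the aryl acetate onto the free primary alcohol, or strip the acetate. Either process caps the alcohol wrongly and exposes the phenol.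
- Fallback: it sets out from 2 and 5 and comes back at 6 by Mitsunobu esterification (PPh3, diisopropyl azodicarboxylate, THF, 0 °C).
- This activates the primary alcohol of 5 instead of the acid, needs no nucleophilic catalyst, and touches no stereocentre because the reacting carbon is a CH2.
- It makes no new compound (F0).

## Further compounds
F1 | step 6 | methyl sinapate | COC(=O)/C=C/c1cc(OC)c(O)c(OC)c1
F2 | step 6 | sinapyl alcohol | COc1cc(/C=C/CO)cc(OC)c1O
F3 | step 6 | racemic syringaresinol (relative configuration drawn) | COc1cc([C@@H]2OC[C@@H]3[C@H]2CO[C@H]3c2cc(OC)c(O)c(OC)c2)cc(OC)c1O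
F4 | step 4 | methyl (E)-4-acetoxy-3,5-dimethoxycinnamate | COC(=O)/C=C/c1cc(OC)c(OC(C)=O)c(OC)c1
F5 | step 4 | methyl (E)-3,4,5-trimethoxycinnamate | COC(=O)/C=C/c1cc(OC)c(OC)c(OC)c1
F6 | step 4 | racemic all-trans dimethyl 3-(4-acetoxy-3,5-dimethoxyphenyl)-4-(3,4,5-trimethoxyphenyl)cyclobutane-1,2-dicarboxylate (relative configuration drawn) | COc1cc([C@@H]2[C@@H](c3cc(OC)c(OC)c(OC)c3)[C@H](C(=O)OC)[C@H]2C(=O)OC)cc(OC)c1OC(C)=O
F0 | step 3 | none | none
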